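## Structural features

The target is built from two benzene rings joined by a benzylic ester, with no stereocentre. Ring A is a methyl resorcylate, numbered here C1 (CO2Me), C2 (CH2O), C3 (H), C4 (OH), C5 (CH3), C6 (OH); locants in systematic compound names follow the usual rules and differ from this numbering. Ring B is haematommic acid: C1′ (carboxyl), C2′ (OH), C3′ (CHO), C4′ (OH), C5′ (H), C6′ (CH3), and the link is C2–CH2–O–C(=O)–C1′. The fragile elements are the aldehyde, the electron-rich rings (each with one free CH that reacts readily with electrophiles such as formaldehyde), and above all the benzylic ester. If that ester is cleaved, the freed ring A benzylic alcohol sits beside the C1 methyl ester and lactonises. The ring B carboxyl is flanked by CH3 and an oxygen, so substitution at its acyl carbon is slow, whereas its carboxylate alkylates normally. The real difficulty is the CH2 carbon on C2: it is meta to both ring oxygens (O4 and O6) and ortho to the ester, so no electrophilic substitution can place it. The key step uses two facts. C2 is the only ring carbon of the 2-methylresorcinol core without an ortho neighbour, so a sterically governed C–H borylation can put a halogen there. The C2–CH2 bond can then be made by cross-coupling with a CH2 nucleophile that already carries the ring B carboxylate.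

## Logic of the disconnections

**20 ⇒ 19.** Only four O–CH2 acetal bonds are cut. Acetals are chosen because they survive organolithium bases, aqueous carbonate and palladium, and because hydrogenolysis (the usual way to unmask phenols) would cleave the benzylic ester. The forward step must remove four aryl acetals without exchanging the benzylic ester and without letting the released formaldehyde equivalent attack C3 or C5′.

**19 ⇒ 7 + 17.** The C2(ring A)–CH2 bond is cut. This is the one bond that ordinary aromatic chemistry cannot make, and cutting it divides the molecule into two arenes of similar size. The ester link stays intact throughout, so a ring A benzylic alcohol never exists. The forward step is an sp2–sp3 coupling in which transfer of the CH2 group must be faster than loss of boron and faster than saponification of either ester.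

**17 ⇒ 15 + 16.** The O–CH2 bond is cut. The hindered acid is esterified through its carboxylate oxygen on an unhindered CH2Br carbon, which avoids the shielded acyl carbon altogether. The forward step needs a weakly nucleophilic carboxylate to displace bromide from an anionic borate.

**15 ⇒ 12.** The C1′–CO2H bond is cut. Compound 12 is symmetric, with two equivalent ring CH groups each next to an acetal oxygen, so the regiochemistry of ring metalation is unambiguous. The forward step requires the aldehyde to be masked in the flask while the ring is lithiated.

**12 ⇒ 9 ⇒ 8.** The C3′–CHO bond is cut, then the two O–CH2 acetal bonds. The carbon between the two acetal oxygens of 9 is the most acidic ring position, so the formyl group goes in first and exactly where it belongs.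

**7 ⇒ 5.** The C1–CO2Me bond is cut. The two equivalent ring CH groups of 5 each lie between bromine and an acetal oxygen, so metalation can occur only there. The forward step needs an amide base that deprotonates without exchanging the bromine, and a temperature low enough to keep the ortho-bromo aryllithium intact.

**5 ⇒ 4 ⇒ 3.** Two O–CH2 acetal bonds are cut, then the oxygens are traced back to methyl ethers. The halogenation that leads to 3 releases HBr in hot aqueous methanol, which aryl acetals would not survive. Bromine is therefore introduced while the oxygens carry methyl groups, and the acetals are put on afterwards. This costs one step and removes the acid-labile group from the only acidic step of the branch.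

**3 ⇒ 1.** The C–Br bond is cut, through the C–B bond of 2. The position is meta to both oxygens and is the only ring CH of 1 without an ortho substituent, so sterically governed borylation is selective for it, and 1 is commercial.

## Other disconnections considered

**Alternative 1:** The cut runs through ring B: C1′–C6′ and C3′–C4′ are broken, which traces ring B back to the ring A benzylic acetoacetate A1 and ethyl crotonate A2. In the forward step the enolate of A1 would add to A2 in a Michael reaction. A Claisen-type closure of the acetyl methyl carbanion onto the ethyl ester would then give the cyclohexane-1,3-dione A3, with two adjacent stereocentres (trans, racemic) that are erased later. C-formylation between the two carbonyls and dehydrogenation would have to follow.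
- In its favour: the substitution pattern of ring B is fixed by construction from cheap acyclic pieces, with no directed metalation and no palladium. The ester link exists before ring B does, so the hindered-acid esterification never arises. On these two points the alternative is the equal or the better of the chosen plan, and it forms two C–C bonds and a ring in one step against one bond in the cross-coupling.
- Against it: A1 can only come from the ring A benzylic alcohol A4, the very compound that lactonises onto its neighbouring methyl ester. The meta CH2 carbon would still have to be introduced by other means.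
- Mechanistically, the alkoxide needed for the annulation would transesterify the unhindered benzylic ester. In A3 the link is a β-keto ester, open to retro-Claisen cleavage and decarboxylation, whereas in the chosen plan it is always a doubly ortho-shielded aroate.
- On step economy, three operations (formylation, aromatisation, deprotection) would follow the key step instead of one. The oxidant for aromatisation would also meet an electron-rich ring A and a new aldehyde.

**Alternative 2:** The cut runs through ring A: C1–C6 and C2–C3 are broken, giving the diene A5 and the ynoate A6, which already carries ring B with its aldehyde as a dioxolane. In the forward step A5 would add across the triple bond in a Diels–Alder reaction. The bicyclo[2.2.2]octadiene would then expel its two-carbon bridge by a retro-Diels–Alder step (Alder–Rickert), and desilylation would give the resorcylate A7.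
- In its favour: the meta relationship of CH2O to both oxygens follows from the polarity match between the unsubstituted diene terminus and the β-carbon of the ynoate, so the same structural problem is solved without halogen or transition metal. Ring A emerges with free hydroxyls, saving two protecting groups. The ring A branch is shorter, since A5 is one silylation from a commercial cyclic diketone and A6 one O-alkylation of a ring B carboxylate. On protecting-group and step economy the alternative is the equal or the better of the chosen plan.
- Against it: expelling the bridge needs prolonged heating well above the temperature of the cross-coupling, in the presence of four acid-sensitive acetal functions and a propargylic ester. The aldehyde must be masked because the electron-rich diene would otherwise add to it.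
- On structure and mechanism, the regiochemistry rests on an electronic bias, not on a pre-placed atom, and A5 is sensitive to adventitious acid. The chosen plan fixes the site by the position of bromine and runs at about 90 °C in aqueous base, at the price of a longer ring A branch and two precious-metal catalysts.

**Alternative 3:** The cuts are the C1′–C(=O) bond of ring B and the O–CH2 bond, giving three components: the acetal A8, a one-carbon carboxylating agent and the ring A benzylic bromide A9. In the forward step A8 would be lithiated at one of its two equivalent ring CH groups and carboxylated. The lithium carboxylate would then be alkylated in the same flask by A9 to give the fully protected A10.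
- In its favour: it is the most convergent plan. The hindered acid is never isolated, and the ester is made by carboxylate alkylation, the same logic as step 8 of the chosen plan, so the two are equal there. No palladium is needed, and the ring B branch takes fewer operations, so on that count the alternative is better.
- Against it: the whole difficulty moves into A9, whose benzylic carbon meta to both oxygens must already be present. Benzylic bromination of A11 would have to distinguish two aryl methyl groups, and avoid bromination at the free ring position and hydrogen abstraction from the acetals.
- Mechanistically, an ortho-(bromomethyl)benzoate such as A9 is itself prone to lactonise on warming, and lithium carboxylates are sluggish nucleophiles in ethereal solvent.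
- On step economy the alternative is shorter once A9 is in hand. The chosen plan is longer but has no step whose site selectivity is open.

Key step: step 9

Remarks on the chemistry: the connectivity of both coupling partners and of the coupling product agrees with the target once the four acetals are removed, so no structural correction is needed. Salts that arise only by proton transfer (for example the potassium salt of 15) are not numbered apart from the parent compound. Orcinol is used in anhydrous form.

## Route

Step 1
Reactants: 1 1,3-dimethoxy-2-methylbenzene (2,6-dimethoxytoluene)
Product: 3 5-bromo-1,3-dimethoxy-2-methylbenzene, via pinacol boronate 2 (not isolated)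
Conditions: [Ir(OMe)(cod)]2 (1 mol %), 4,4′-di-tert-butyl-2,2′-bipyridine (2 mol %), B2pin2 (0.6 equiv), cyclohexane, 80 °C; evaporate; CuBr2 (3 equiv), MeOH–H2O (1:1), 80 °C
Reagents that add atoms: CuBr2, [Cu+2].[Br-].[Br-]; bis(pinacolato)diboron, CC1(C)OB(OC1(C)C)B1OC(C)(C)C(C)(C)O1 (its boron is carried only as far as 2)
Why: Sterically governed iridium-catalysed C–H borylation should reach only the single ring CH of 1 that has no ortho substituent; divalent copper then turns the aryl boronate into the bromide (one-pot borylation/bromodeboronation). The methyl ethers are inert to the HBr released, which is why the halogen is installed before any acetal protecting group.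

Step 2
Reactants: 3 5-bromo-1,3-dimethoxy-2-methylbenzene
Product: 4 5-bromo-2-methylbenzene-1,3-diol
Conditions: BBr3 (3 equiv), CH2Cl2, −78 °C → rt; H2O, 0 °C
Reagents that add atoms: none
Why: Lewis-acid cleavage of aryl methyl ethers: bromide displaces the methyl group of the boron-complexed ether and water frees the phenols; the aryl bromide is untouched.

Step 3
Reactants: 4 5-bromo-2-methylbenzene-1,3-diol
Product: 5 5-bromo-1,3-bis(methoxymethoxy)-2-methylbenzene
Conditions: MOMCl (3 equiv), iPr2NEt (4 equiv), CH2Cl2, 0 °C → rt
Reagents that add atoms: chloromethyl methyl ether, COCCl
Why: O-alkylation of the phenols by an α-chloro ether; the acetals later direct the metalation and tolerate the base and palladium of the coupling.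

Step 4
Reactants: 5 5-bromo-1,3-bis(methoxymethoxy)-2-methylbenzene
Product: 7 methyl 6-bromo-2,4-bis(methoxymethoxy)-3-methylbenzoate, via aryllithium 6 (not isolated)
Conditions: LDA (1.2 equiv), THF, −78 °C, 1 h; ClCO2Me (2 equiv), −78 °C → rt
Reagents that add atoms: methyl chloroformate, COC(=O)Cl
Why: Directed ortho-metalation: the two equivalent ring CH groups of 5 each lie between bromine (inductive acidification) and an acetal oxygen (coordination), and an amide base deprotonates without bromine–lithium exchange. At −78 °C the ortho-bromo aryllithium should not lose LiBr, and acylation by the chloroformate gives the ester.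

Step 5
Reactants: 8 orcinol (5-methylbenzene-1,3-diol)
Product: 9 1,3-bis(methoxymethoxy)-5-methylbenzene
Conditions: MOMCl (3 equiv), iPr2NEt (4 equiv), CH2Cl2, 0 °C → rt
Reagents that add atoms: chloromethyl methyl ether, COCCl
Why: Same phenol O-alkylation as in step 3; the two acetals set up the cooperative metalation of the next step.

Step 6
Reactants: 9 1,3-bis(methoxymethoxy)-5-methylbenzene
Product: 12 2,6-bis(methoxymethoxy)-4-methylbenzaldehyde, via aryllithium 10 (not isolated), via lithium aminoalkoxide 11 (not isolated)
Conditions: n-BuLi (1.1 equiv), TMEDA (1.1 equiv), THF, 0 °C, 1 h; DMF (1.5 equiv), 0 °C → rt; H2O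
Reagents that add atoms: N,N-dimethylformamide, CN(C)C=O
Why: Directed ortho-metalation at the carbon between the two acetal oxygens, the most acidic ring position, followed by formylation with DMF; the tetrahedral adduct collapses to the aldehyde on hydrolysis.

Step 7
Reactants: 12 2,6-bis(methoxymethoxy)-4-methylbenzaldehyde
Product: 15 3-formyl-2,4-bis(methoxymethoxy)-6-methylbenzoic acid, via piperazinyl alkoxide 13 (not isolated), via ring-lithiated alkoxide 14 (not isolated)
Conditions: 1-methylpiperazine (1.1 equiv), n-BuLi (1.1 equiv), THF, −20 °C, then 12; n-BuLi (2 equiv), TMEDA, −20 °C, 3 h; CO2, −78 °C → 0 °C; 1 M HCl to pH 3, 0 °C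
Reagents that add atoms: carbon dioxide, O=C=O
Why: In situ protection of the aldehyde as an α-amino alkoxide (Comins protocol) allows directed ortho-metalation beside an acetal oxygen; the two ring CH groups are equivalent, so one regioisomer is possible. Carboxylation and a brief cold acidic work-up release acid and aldehyde together while the aryl acetals should survive.

Step 8
Reactants: 15 3-formyl-2,4-bis(methoxymethoxy)-6-methylbenzoic acid; 16 potassium bromomethyltrifluoroborate
Product: 17 potassium {[3-formyl-2,4-bis(methoxymethoxy)-6-methylbenzoyl]oxymethyl}trifluoroborate
Conditions: KHCO3 (1.1 equiv), KI (10 mol %), DMF, 70 °C; evaporate, extract into acetone, precipitate with Et2O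
Reagents that add atoms: none
Why: SN2 displacement of bromide from the unhindered CH2 carbon by the potassium carboxylate, with iodide catalysis; this is the known substitution chemistry of halomethyltrifluoroborates with oxygen nucleophiles. Esterification through the carboxylate oxygen bypasses the shielded acyl carbon.

Step 9
Reactants: 7 methyl 6-bromo-2,4-bis(methoxymethoxy)-3-methylbenzoate; 17 potassium {[3-formyl-2,4-bis(methoxymethoxy)-6-methylbenzoyl]oxymethyl}trifluoroborate
Product: 19 methyl 6-({[3-formyl-2,4-bis(methoxymethoxy)-6-methylbenzoyl]oxy}methyl)-2,4-bis(methoxymethoxy)-3-methylbenzoate, via boronic acid 18 (not isolated)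
Conditions: Pd(OAc)2 (5 mol %), RuPhos (10 mol %), K2CO3 (3 equiv), 17 (1.3 equiv), 1,4-dioxane–H2O (10:1), degassed, 90 °C
Reagents that add atoms: none
Why: Pd(OAc)2 is reduced in the flask to a RuPhos-ligated zerovalent palladium species that inserts into the C–Br bond of 7, the flanking ester making that carbon electrophilic enough despite the two alkoxy groups. Carbonate and water slowly hydrolyse 17 to the boronic acid 18, whose CH2 group is transferred to the arylpalladium hydroxide, and reductive elimination forms the C2(ring A)–CH2 bond. The closest known reaction type is the Suzuki–Miyaura coupling of potassium acyloxymethyl- and alkoxymethyltrifluoroborates with aryl halides under Pd(OAc)2/RuPhos catalysis. No ring is closed and no stereocentre is created. Site selectivity is settled by the position of bromine, and the CH2 group has no β-hydrogen, so β-hydride elimination cannot intervene. What the step needs is chemoselectivity: transmetalation must outrun protodeboronation of 18 and saponification of either ester; both esters are shielded by two ortho substituents, and the slow release of 18 keeps its concentration low. The aldehyde is non-enolisable and flanked by two acetal oxygens, and the acetals are inert to aqueous carbonate.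

Step 10
Reactants: 19 methyl 6-({[3-formyl-2,4-bis(methoxymethoxy)-6-methylbenzoyl]oxy}methyl)-2,4-bis(methoxymethoxy)-3-methylbenzoate
Product: 20 methyl 6-{[(3-formyl-2,4-dihydroxy-6-methylbenzoyl)oxy]methyl}-2,4-dihydroxy-3-methylbenzoate
Conditions: HCl (4 M in 1,4-dioxane, 10 equiv), MeOH–THF (1:1), 40 °C; then H2O, rt
Reagents that add atoms: none
Why: Acid-catalysed acetal exchange transfers each methoxymethyl group to methanol, which also traps the formaldehyde equivalent away from the free ring positions. The benzylic carbon is meta to both oxygens, so it should not ionise, and both ester carbonyls are doubly ortho-shielded against methanolysis. Any dimethyl acetal formed at the aldehyde reverts when water is added.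

## Compound list

1 | 1,3-dimethoxy-2-methylbenzene (2,6-dimethoxytoluene) | COc1cccc(OC)c1C | starting material
2 | 2-(3,5-dimethoxy-4-methylphenyl)-4,4,5,5-tetramethyl-1,3,2-dioxaborolane | COc1cc(B2OC(C)(C)C(C)(C)O2)cc(OC)c1C | intermediate
3 | 5-bromo-1,3-dimethoxy-2-methylbenzene | COc1cc(Br)cc(OC)c1C | intermediate
4 | 5-bromo-2-methylbenzene-1,3-diol | Cc1c(O)cc(Br)cc1O | intermediate
5 | 5-bromo-1,3-bis(methoxymethoxy)-2-methylbenzene | COCOc1cc(Br)cc(OCOC)c1C | intermediate
6 | [6-bromo-2,4-bis(methoxymethoxy)-3-methylphenyl]lithium | [Li]c1c(Br)cc(OCOC)c(C)c1OCOC | intermediate
7 | methyl 6-bromo-2,4-bis(methoxymethoxy)-3-methylbenzoate | COC(=O)c1c(Br)cc(OCOC)c(C)c1OCOC | intermediate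
8 | orcinol (5-methylbenzene-1,3-diol) | Cc1cc(O)cc(O)c1 | starting material
9 | 1,3-bis(methoxymethoxy)-5-methylbenzene | Cc1cc(OCOC)cc(OCOC)c1 | intermediate
10 | [2,6-bis(methoxymethoxy)-4-methylphenyl]lithium | [Li]c1c(OCOC)cc(C)cc1OCOC | intermediate
11 | lithium [2,6-bis(methoxymethoxy)-4-methylphenyl](dimethylamino)methanolate (racemic) | [Li+].[O-]C(N(C)C)c1c(OCOC)cc(C)cc1OCOC | intermediate
12 | 2,6-bis(methoxymethoxy)-4-methylbenzaldehyde | Cc1cc(OCOC)c(C=O)c(OCOC)c1 | intermediate
13 | lithium [2,6-bis(methoxymethoxy)-4-methylphenyl](4-methylpiperazin-1-yl)methanolate (racemic) | [Li+].[O-]C(N1CCN(C)CC1)c1c(OCOC)cc(C)cc1OCOC | intermediate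
14 | lithium [3-lithio-2,6-bis(methoxymethoxy)-4-methylphenyl](4-methylpiperazin-1-yl)methanolate (racemic) | [Li+].[O-]C(N1CCN(C)CC1)c1c(OCOC)cc(C)c([Li])c1OCOC | intermediate
15 | 3-formyl-2,4-bis(methoxymethoxy)-6-methylbenzoic acid | Cc1cc(OCOC)c(C=O)c(OCOC)c1C(=O)O | intermediate
16 | potassium bromomethyltrifluoroborate | [K+].F[B-](F)(F)CBr | starting material
17 | potassium {[3-formyl-2,4-bis(methoxymethoxy)-6-methylbenzoyl]oxymethyl}trifluoroborate | [K+].F[B-](F)(F)COC(=O)c1c(C)cc(OCOC)c(C=O)c1OCOC | intermediate
18 | {[3-formyl-2,4-bis(methoxymethoxy)-6-methylbenzoyl]oxymethyl}boronic acid | OB(O)COC(=O)c1c(C)cc(OCOC)c(C=O)c1OCOC | intermediate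
19 | methyl 6-({[3-formyl-2,4-bis(methoxymethoxy)-6-methylbenzoyl]oxy}methyl)-2,4-bis(methoxymethoxy)-3-methylbenzoate | COC(=O)c1c(COC(=O)c2c(C)cc(OCOC)c(C=O)c2OCOC)cc(OCOC)c(C)c1OCOC | intermediate
20 | methyl 6-{[(3-formyl-2,4-dihydroxy-6-methylbenzoyl)oxy]methyl}-2,4-dihydroxy-3-methylbenzoate (CNP0122264.0) | COC(=O)c1c(COC(=O)c2c(C)cc(O)c(C=O)c2O)cc(O)c(C)c1O | target

## Step count and least certain steps

Total step count: 10. Longest linear sequence: 6 steps (steps 1–4, 9, 10; the ring B branch through steps 5–8, 9, 10 is equally long).

**Step 9 (key step).** The most likely failure is protodeboronation of the CH2–B bond outrunning transmetalation, with saponification of an ester (and then lactonisation on ring A), hydrodebromination of 7, and ionisation of the new benzylic C–O bond by zerovalent palladium as further drains. The fallback replaces the boron nucleophile and the aqueous base by a tin nucleophile under anhydrous, neutral conditions. It sets out from 15, which would be O-alkylated with tributyl(iodomethyl)stannane (K2CO3, DMF) to give (tributylstannyl)methyl 3-formyl-2,4-bis(methoxymethoxy)-6-methylbenzoate F1. Stille coupling of F1 with 7 (Pd(PPh3)4, CuI, DMF, 80 °C) should transfer the α-oxygenated CH2 group in preference to butyl and rejoins the route at 19.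

**Step 4.** The ortho-bromo aryllithium may lose LiBr to an aryne, exchange halogen between molecules, or form incompletely because the acidity is borderline for an amide base. The fallback builds the ester carbon by electrophilic substitution. It sets out from 4, where Vilsmeier formylation (POCl3, DMF, then H2O) can only go to the position ortho and para to the hydroxyls and should give 6-bromo-2,4-dihydroxy-3-methylbenzaldehyde F2. Acetal protection (MOMCl, iPr2NEt) would give 6-bromo-2,4-bis(methoxymethoxy)-3-methylbenzaldehyde F3. Pinnick oxidation (NaClO2, NaH2PO4, 2-methyl-2-butene) would give 6-bromo-2,4-bis(methoxymethoxy)-3-methylbenzoic acid F4, and O-methylation (MeI, K2CO3, DMF) rejoins the route at 7.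

**Step 7.** Competing deprotonation of the ring methyl group, addition of n-BuLi to aldehyde that is incompletely masked, slow lithiation at a ring position flanked by methyl, or loss of an acetal during acidification may lower the return. The fallback isolates a covalent acetal instead of masking in the flask. It sets out from 12, which with HC(OMe)3 and catalytic pyridinium p-toluenesulfonate in MeOH should give 2-(dimethoxymethyl)-1,3-bis(methoxymethoxy)-5-methylbenzene F5. Lithiation (s-BuLi, TMEDA, THF, −78 °C) and carboxylation would give 3-(dimethoxymethyl)-2,4-bis(methoxymethoxy)-6-methylbenzoic acid F6. Brief stirring at pH 3 in THF–H2O should hydrolyse the dimethyl acetal, which is far more labile than the aryl acetals, and rejoins the route at 15.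

**Step 8.** Substitution by a weakly nucleophilic, hindered carboxylate at the carbon of an anionic borate may be slow, and prolonged heating risks solvolysis of the B–F bonds; separation from KBr may also be troublesome. The fallback alkylates a neutral boronic ester first. It sets out from 15, which with 2-(bromomethyl)-4,4,5,5-tetramethyl-1,3,2-dioxaborolane and K2CO3 in MeCN should give (4,4,5,5-tetramethyl-1,3,2-dioxaborolan-2-yl)methyl 3-formyl-2,4-bis(methoxymethoxy)-6-methylbenzoate F7. Treatment with KHF2 in aqueous MeOH at 0 °C rejoins the route at 17.

**Step 10.** The two acetals that are not next to a carbonyl may cleave slowly at a temperature where methanolysis of the benzylic ester stays negligible. Forcing the reaction invites ester exchange followed by lactonisation on ring A, and alkylation of C3 or C5′ by the released formaldehyde equivalent. The fallback exchanges the acetals for silyl ethers under buffered, aprotic conditions. It sets out from 19, which with TMSOTf and 2,2′-bipyridyl in MeCN at 0 °C should give methyl 6-({[3-formyl-6-methyl-2,4-bis(trimethylsilyloxy)benzoyl]oxy}methyl)-3-methyl-2,4-bis(trimethylsilyloxy)benzoate F8. The methoxymethyl groups are held as pyridinium salts until work-up, and water then cleaves the aryl silyl ethers and rejoins the route at 20.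

## Further compounds

F1 | step 9 | (tributylstannyl)methyl 3-formyl-2,4-bis(methoxymethoxy)-6-methylbenzoate | CCCC[Sn](CCCC)(CCCC)COC(=O)c1c(C)cc(OCOC)c(C=O)c1OCOC
F2 | step 4 | 6-bromo-2,4-dihydroxy-3-methylbenzaldehyde | O=Cc1c(Br)cc(O)c(C)c1O
F3 | step 4 | 6-bromo-2,4-bis(methoxymethoxy)-3-methylbenzaldehyde | O=Cc1c(Br)cc(OCOC)c(C)c1OCOC
F4 | step 4 | 6-bromo-2,4-bis(methoxymethoxy)-3-methylbenzoic acid | OC(=O)c1c(Br)cc(OCOC)c(C)c1OCOC
F5 | step 7 | 2-(dimethoxymethyl)-1,3-bis(methoxymethoxy)-5-methylbenzene | COC(OC)c1c(OCOC)cc(C)cc1OCOC
F6 | step 7 | 3-(dimethoxymethyl)-2,4-bis(methoxymethoxy)-6-methylbenzoic acid | COC(OC)c1c(OCOC)cc(C)c(C(=O)O)c1OCOC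
F7 | step 8 | (4,4,5,5-tetramethyl-1,3,2-dioxaborolan-2-yl)methyl 3-formyl-2,4-bis(methoxymethoxy)-6-methylbenzoate | CC1(C)OB(COC(=O)c2c(C)cc(OCOC)c(C=O)c2OCOC)OC1(C)C
F8 | step 10 | methyl 6-({[3-formyl-6-methyl-2,4-bis(trimethylsilyloxy)benzoyl]oxy}methyl)-3-methyl-2,4-bis(trimethylsilyloxy)benzoate | COC(=O)c1c(COC(=O)c2c(C)cc(O[Si](C)(C)C)c(C=O)c2O[Si](C)(C)C)cc(O[Si](C)(C)C)c(C)c1O[Si](C)(C)C
A1 | alternative 1 | methyl 2,4-bis(methoxymethoxy)-3-methyl-6-{[(3-oxobutanoyl)oxy]methyl}benzoate | CC(=O)CC(=O)OCc1cc(OCOC)c(C)c(OCOC)c1C(=O)OC
A2 | alternative 1 | ethyl (E)-but-2-enoate (ethyl crotonate) | C/C=C/C(=O)OCC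
A3 | alternative 1 | [2-(methoxycarbonyl)-3,5-bis(methoxymethoxy)-4-methylphenyl]methyl trans-6-methyl-2,4-dioxocyclohexane-1-carboxylate (racemic, one enantiomer drawn) | O=C1CC(=O)C[C@H](C)[C@H]1C(=O)OCc1cc(OCOC)c(C)c(OCOC)c1C(=O)OC
A4 | alternative 1 | methyl 6-(hydroxymethyl)-2,4-bis(methoxymethoxy)-3-methylbenzoate | COC(=O)c1c(CO)cc(OCOC)c(C)c1OCOC
A5 | alternative 2 | 2-methyl-1,3-bis(trimethylsilyloxy)cyclohexa-1,3-diene | C[Si](C)(C)OC1=C(C)C(O[Si](C)(C)C)=CCC1
A6 | alternative 2 | methyl 4-{[3-(1,3-dioxolan-2-yl)-2,4-bis(methoxymethoxy)-6-methylbenzoyl]oxy}but-2-ynoate | COC(=O)C#CCOC(=O)c1c(C)cc(OCOC)c(C2OCCO2)c1OCOC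
A7 | alternative 2 | methyl 6-({[3-(1,3-dioxolan-2-yl)-2,4-bis(methoxymethoxy)-6-methylbenzoyl]oxy}methyl)-2,4-dihydroxy-3-methylbenzoate | COC(=O)c1c(COC(=O)c2c(C)cc(OCOC)c(C3OCCO3)c2OCOC)cc(O)c(C)c1O
A8 | alternative 3 | 2-[2,6-bis(methoxymethoxy)-4-methylphenyl]-1,3-dioxolane | Cc1cc(OCOC)c(C2OCCO2)c(OCOC)c1
A9 | alternative 3 | methyl 6-(bromomethyl)-2,4-bis(methoxymethoxy)-3-methylbenzoate | COC(=O)c1c(CBr)cc(OCOC)c(C)c1OCOC
A10 | alternative 3 | methyl 6-({[3-(1,3-dioxolan-2-yl)-2,4-bis(methoxymethoxy)-6-methylbenzoyl]oxy}methyl)-2,4-bis(methoxymethoxy)-3-methylbenzoate | COC(=O)c1c(COC(=O)c2c(C)cc(OCOC)c(C3OCCO3)c2OCOC)cc(OCOC)c(C)c1OCOC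
A11 | alternative 3 | methyl 2,4-bis(methoxymethoxy)-3,6-dimethylbenzoate | COC(=O)c1c(C)cc(OCOC)c(C)c1OCOC
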